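**Retrosynthetic overview**

1. Brevipolide G ⇒ (last step) open the C2′–C4′ cyclopropane bond to a C5′ ketone enolate plus a cis C1′/C2′ epoxide (3-exo-tet, inversion at C2′, C1′–O becomes the carbinol), mirroring the likely biogenesis from a (Z)-alkenyl pyranone epoxide.
2. Epoxy lactone ⇒ cis-epoxy aldehyde + but-3-enoate dienolate (vinylogous aldol, then δ-lactonisation of the (Z)-5-hydroxy-2-enoate, as in polyketide off-loading).
3. cis-Epoxy aldehyde ⇒ (Z)-allylic alcohol (Sharpless epoxidation) ⇒ terminal alkene + (Z)-but-2-ene-1,4-diol (Z-selective cross-metathesis).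
4. Alkene keto ester ⇒ methyl L-lactate (one-pot Weinreb/Grignard; supplies C6′) + O-silyl p-coumaric acid.
5. Ring order: oxirane (temporary) → δ-lactone → cyclopropane.

Atom labels: lactone O1, C2(=O), C3=C4, C5, C6; side chain C1′ (CHOH), C2′/C3′/C4′ (cyclopropane, C3′ = CH2), C5′ (C=O), C6′ (CH–O), C7′ (CH3).

Assumption: the biogenesis is taken to be δ-lactonisation of a (Z)-5-hydroxy-2-enoyl polyketide and cyclopropane closure by the C5′ ketone enolate on C2′ of a cis-C1′/C2′ epoxide.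

Assumption: in step 8 the (R)-ligand is taken as the enantiomer that gives the 6R lactone (the same sense as the substrate bias); if a test run shows the opposite sense, the (S)-ligand is used.

**Route**

Step 1
Reactants: 1 p-coumaric acid [(E)-3-(4-hydroxyphenyl)prop-2-enoic acid]
Product: 3 (E)-3-[4-(tert-butyldimethylsilyloxy)phenyl]prop-2-enoic acid, via bis-silyl ester 2 (not isolated)
Conditions: TBSCl (2.3 equiv), imidazole (5 equiv), DMF, rt, 12 h; then AcOH/THF/H2O (1:3:1), rt, 1 h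
Reagents that add atoms: tert-butyldimethylsilyl chloride (TBSCl), CC(C)(C)[Si](C)(C)Cl
Why: Silyl protection of both acidic groups followed by selective hydrolysis of the much more labile silyl ester leaves only the aryl silyl ether, which masks the phenol in the Lewis-acidic, oxidative and basic steps that follow (no stereocentre).

Step 2
Reactants: 4 methyl (S)-lactate; 5 but-3-en-1-ylmagnesium bromide
Product: 7 (S)-2-hydroxyhept-6-en-3-one, via Weinreb amide 6 (not isolated)
Conditions: MeNHOMe·HCl (2.5 equiv), iPrMgCl (5 equiv), THF, −20 → 0 °C; then 5 (4 equiv, THF), 0 °C → rt; aq. NH4Cl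
Reagents that add atoms: none
Why: One-pot Weinreb ketone synthesis, in which ClMgN(Me)OMe turns the ester into the N-methoxy-N-methylamide and the Grignard reagent then adds only once because the N,O-chelated tetrahedral adduct survives until work-up; the lactate centre (future C6′, S) is kept because it sits next to a magnesium alkoxide and is not enolised.

Step 3
Reactants: 7 (S)-2-hydroxyhept-6-en-3-one; 3 (E)-3-[4-(tert-butyldimethylsilyloxy)phenyl]prop-2-enoic acid
Product: 8 (S)-3-oxohept-6-en-2-yl (E)-3-[4-(tert-butyldimethylsilyloxy)phenyl]prop-2-enoate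
Conditions: DCC (1.2 equiv), DMAP (0.1 equiv), CH2Cl2, 0 °C → rt
Reagents that add atoms: none
Why: Steglich esterification acylates the ketol oxygen without touching the C–O bond, so C6′ keeps the S configuration of L-lactate, and catalytic DMAP at 0 °C does not epimerise α-acyloxy ketones of this kind.

Step 4
Reactants: 8 (S)-3-oxohept-6-en-2-yl ester; 9 (Z)-but-2-ene-1,4-diol
Product: 10 (S,Z)-8-hydroxy-3-oxooct-6-en-2-yl (E)-3-[4-(tert-butyldimethylsilyloxy)phenyl]prop-2-enoate
Conditions: Ru(SIMes)(=CH-C6H4-2-OiPr)(S2C6H2Cl2) (5 mol %; S2C6H2Cl2 = 3,6-dichlorobenzene-1,2-dithiolate), 9 (3 equiv), THF, 22 °C, 8 h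
Reagents that add atoms: none
Why: Z-selective olefin cross-metathesis, in which the cis-diol supplies a Ru=CH–CH2OH carbene and the dithiolate ligand enforces all-syn metallacyclobutanes, so the new C1′=C2′ alkene forms cis (expected >94:6) while the electron-poor cinnamate alkene stays inert.

Step 5
Reactants: 10 (S,Z)-8-hydroxy-3-oxooct-6-en-2-yl ester
Product: 11 (S)-5-[(2S,3R)-3-(hydroxymethyl)oxiran-2-yl]-3-oxopentan-2-yl (E)-3-[4-(tert-butyldimethylsilyloxy)phenyl]prop-2-enoate
Conditions: Ti(OiPr)4 (0.2 equiv), D-(−)-diethyl tartrate (0.26 equiv), t-BuOOH (2 equiv, isooctane), 4 Å MS, CH2Cl2, −15 °C, 48 h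
Reagents that add atoms: tert-butyl hydroperoxide, CC(C)(C)OO
Why: Sharpless asymmetric epoxidation, in which the Ti(OiPr)4/D-(−)-tartrate catalyst delivers the peroxide oxygen to the face of the (Z)-allylic alcohol that gives the (2S,3R)-cis-epoxy alcohol, fixing C1′ (S in the target) and C2′ (S, to be inverted in step 9); ketone, esters and cinnamate are not oxidised.

Step 6
Reactants: 11 cis-epoxy alcohol
Product: 12 (S)-5-[(2S,3S)-3-formyloxiran-2-yl]-3-oxopentan-2-yl (E)-3-[4-(tert-butyldimethylsilyloxy)phenyl]prop-2-enoate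
Conditions: PhI(OAc)2 (1.1 equiv), TEMPO (0.1 equiv), CH2Cl2, 0 °C → rt, 3 h
Reagents that add atoms: none
Why: TEMPO/PhI(OAc)2 (oxoammonium) oxidation converts the primary alcohol into the aldehyde under near-neutral conditions that leave the cis-epoxide, whose α-carbon is not enolisable, unchanged.

Step 7
Reactants: 13 but-3-enoic acid; 14 phenol
Product: 15 phenyl but-3-enoate
Conditions: DCC (1.05 equiv), DMAP (0.05 equiv), CH2Cl2, 0 °C, 2 h
Reagents that add atoms: none
Why: Steglich esterification at 0 °C with little DMAP gives the aryl ester before the double bond can move into conjugation; the phenyl ester is used because it is acidic enough for soft enolisation and is a good leaving group for lactonisation.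

Step 8
Reactants: 12 cis-epoxy aldehyde; 15 phenyl but-3-enoate
Product: 17 (S)-3-oxo-5-[(2S,3S)-3-[(R)-6-oxo-3,6-dihydro-2H-pyran-2-yl]oxiran-2-yl]pentan-2-yl (E)-3-[4-(tert-butyldimethylsilyloxy)phenyl]prop-2-enoate, via (Z)-hydroxy enoate 16 (not isolated)
Conditions: Cu(MeCN)4PF6 (5 mol %), (R)-DTBM-SEGPHOS (5.5 mol %), Et3N (0.3 equiv), 15 (1.5 equiv), THF, −20 °C, 24 h
Reagents that add atoms: none
Why: Direct catalytic vinylogous aldol reaction followed by lactonisation, in which the dienolate formed from 15 on the Cu(MeCN)4PF6/bisphosphine catalyst adds through its γ-carbon in a cyclic transition state to give the (Z)-enoate 16, whose C6 alkoxide closes the δ-lactone with loss of phenol; C6 (R) is set by the chiral catalyst acting in the same sense as the Cornforth/Felkin–Anh preference of the cis-epoxy aldehyde (attack anti to the epoxide C–O, giving the C6–O/C1′–O anti relationship).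

Step 9
Reactants: 17 epoxy lactone
Product: 20 brevipolide G, via lithium enolate 18 (not isolated), via O-TBS-brevipolide G 19 (not isolated)
Conditions: Et3Al (1.2 equiv), THF, −78 °C; LiN(SiMe3)2 (1.15 equiv), −78 → −50 °C, 2 h; AcOH (6 equiv); then Bu4NF (5 equiv), 0 °C, 30 min
Reagents that add atoms: none
Why: Enolate–epoxide 3-exo-tet cyclopropanation (Stork-type epoxide-opening ring closure, promoted by Et3Al), in which the hindered amide base removes a C4′ proton (less hindered than the C6′ methine, far more acidic than the lactone γ-protons), the enolate carbon attacks C2′ anti to the Al-activated epoxide C–O bond (SN2 inversion at C2′, C1′–O kept as the S carbinol), the acyl and carbinol groups end up trans on the new ring (sets C4′), and buffered fluoride then cleaves the aryl silyl ether.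

**Compound list**

1 | (E)-3-(4-hydroxyphenyl)prop-2-enoic acid (p-coumaric acid) | OC(=O)/C=C/c1ccc(O)cc1 | starting material
2 | tert-butyldimethylsilyl (E)-3-[4-(tert-butyldimethylsilyloxy)phenyl]prop-2-enoate | CC(C)(C)[Si](C)(C)OC(=O)/C=C/c1ccc(O[Si](C)(C)C(C)(C)C)cc1 | intermediate
3 | (E)-3-[4-(tert-butyldimethylsilyloxy)phenyl]prop-2-enoic acid | OC(=O)/C=C/c1ccc(O[Si](C)(C)C(C)(C)C)cc1 | intermediate
4 | methyl (S)-2-hydroxypropanoate (methyl L-lactate) | C[C@H](O)C(=O)OC | starting material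
5 | but-3-en-1-ylmagnesium bromide | C=CCC[Mg]Br | starting material
6 | (S)-2-hydroxy-N-methoxy-N-methylpropanamide | C[C@H](O)C(=O)N(C)OC | intermediate
7 | (S)-2-hydroxyhept-6-en-3-one | C[C@H](O)C(=O)CCC=C | intermediate
8 | (S)-3-oxohept-6-en-2-yl (E)-3-[4-(tert-butyldimethylsilyloxy)phenyl]prop-2-enoate | C[C@H](OC(=O)/C=C/c1ccc(O[Si](C)(C)C(C)(C)C)cc1)C(=O)CCC=C | intermediate
9 | (Z)-but-2-ene-1,4-diol | OC/C=C\CO | starting material
10 | (S,Z)-8-hydroxy-3-oxooct-6-en-2-yl (E)-3-[4-(tert-butyldimethylsilyloxy)phenyl]prop-2-enoate | C[C@H](OC(=O)/C=C/c1ccc(O[Si](C)(C)C(C)(C)C)cc1)C(=O)CC/C=C\CO | intermediate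
11 | (S)-5-[(2S,3R)-3-(hydroxymethyl)oxiran-2-yl]-3-oxopentan-2-yl (E)-3-[4-(tert-butyldimethylsilyloxy)phenyl]prop-2-enoate (cis-epoxide) | C[C@H](OC(=O)/C=C/c1ccc(O[Si](C)(C)C(C)(C)C)cc1)C(=O)CC[C@@H]1O[C@@H]1CO | intermediate
12 | (S)-5-[(2S,3S)-3-formyloxiran-2-yl]-3-oxopentan-2-yl (E)-3-[4-(tert-butyldimethylsilyloxy)phenyl]prop-2-enoate (cis-epoxide) | C[C@H](OC(=O)/C=C/c1ccc(O[Si](C)(C)C(C)(C)C)cc1)C(=O)CC[C@@H]1O[C@@H]1C=O | intermediate
13 | but-3-enoic acid | C=CCC(=O)O | starting material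
14 | phenol | Oc1ccccc1 | starting material
15 | phenyl but-3-enoate | C=CCC(=O)Oc1ccccc1 | intermediate
16 | phenyl (2Z,5R)-5-hydroxy-5-{(2R,3S)-3-[(4S)-4-({(E)-3-[4-(tert-butyldimethylsilyloxy)phenyl]prop-2-enoyl}oxy)-3-oxopentyl]oxiran-2-yl}pent-2-enoate | C[C@H](OC(=O)/C=C/c1ccc(O[Si](C)(C)C(C)(C)C)cc1)C(=O)CC[C@@H]1O[C@@H]1[C@H](O)C/C=C\C(=O)Oc1ccccc1 | intermediate
17 | (S)-3-oxo-5-[(2S,3S)-3-[(R)-6-oxo-3,6-dihydro-2H-pyran-2-yl]oxiran-2-yl]pentan-2-yl (E)-3-[4-(tert-butyldimethylsilyloxy)phenyl]prop-2-enoate (cis-epoxide) | C[C@H](OC(=O)/C=C/c1ccc(O[Si](C)(C)C(C)(C)C)cc1)C(=O)CC[C@@H]1O[C@@H]1[C@H]1CC=CC(=O)O1 | intermediate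
18 | lithium (Z)-enolate of 17 (C4′=C5′–OLi) | C[C@H](OC(=O)/C=C/c1ccc(O[Si](C)(C)C(C)(C)C)cc1)C(/[O-])=C/C[C@@H]1O[C@@H]1[C@H]1CC=CC(=O)O1.[Li+] | intermediate
19 | (S)-1-[(1S,2S)-2-[(S)-hydroxy[(R)-6-oxo-3,6-dihydro-2H-pyran-2-yl]methyl]cyclopropyl]-1-oxopropan-2-yl (E)-3-[4-(tert-butyldimethylsilyloxy)phenyl]prop-2-enoate (O-TBS-brevipolide G) | C[C@H](OC(=O)/C=C/c1ccc(O[Si](C)(C)C(C)(C)C)cc1)C(=O)[C@H]1C[C@@H]1[C@H](O)[C@H]1CC=CC(=O)O1 | intermediate
20 | brevipolide G: (S)-1-[(1S,2S)-2-[(S)-hydroxy[(R)-6-oxo-3,6-dihydro-2H-pyran-2-yl]methyl]cyclopropyl]-1-oxopropan-2-yl (E)-3-(4-hydroxyphenyl)prop-2-enoate | C[C@H](OC(=O)/C=C/c1ccc(O)cc1)C(=O)[C@H]1C[C@@H]1[C@H](O)[C@H]1CC=CC(=O)O1 | target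

**Step count and risks**

Total steps: 9. Longest linear sequence: 7 (steps 2, 3, 4, 5, 6, 8, 9 from methyl L-lactate; steps 1 and 7 are one-step side branches).

Most likely to fail:

Step 9. The enolate must form at C4′ and close onto the epoxide faster than the lactone is deprotonated at its γ-position or the C6′ methine is enolised (C6′ epimerisation or acyl shift). The fallback keeps the lactone masked as a base-inert acetal during the ring closure. It sets out from 12: a hetero-Diels–Alder reaction with (E)-1-methoxybuta-1,3-diene, catalysed by CrCl(L) (trivalent chromium; L = the tridentate Schiff base of cis-1-aminoindan-2-ol and 3-(1-adamantyl)-2-hydroxy-5-methylbenzaldehyde, the enantiomer that reinforces the substrate bias; 4 Å MS), gives the cis-2-methoxy-dihydropyran acetal F1. Treatment with LiN(SiMe3)2/Et3Al as in step 9 closes the cyclopropane to the cyclopropyl carbinol acetal F2. PPTS in wet acetone hydrolyses the allylic acetal to the lactol F3, and MnO2 in CH2Cl2 oxidises only this allylic lactol to the lactone. The route is rejoined at 19, which is desilylated with Bu4NF/AcOH to 20.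

Step 8. The copper-catalysed vinylogous aldol–lactonisation has not been run on a cis-epoxy aldehyde that also carries a ketone, and the ligand sense is assumed. The fallback builds the lactone by allylation, acylation and ring-closing metathesis instead. It sets out from 12: (+)-Ipc2B(allyl) (Et2O, −78 °C; pH 7 buffer/H2O2 work-up), reagent control matched with the substrate preference, gives the (R)-homoallylic alcohol F4. Acryloyl chloride/iPr2NEt (CH2Cl2, 0 °C) gives the acrylate F5. The second-generation Grubbs catalyst RuCl2(SIMes)(PCy3)(=CHPh) (CH2Cl2, 40 °C) closes the pyranone, and the route is rejoined at 17.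

Step 5. (Z)-Disubstituted allylic alcohols are the slowest and least selective class in the Sharpless epoxidation, so conversion and diastereomer ratio may be inadequate. The fallback forms the lactone first and epoxidises under control of the C6 centre. It sets out from 10: MnO2 (CH2Cl2, 0 °C) gives the (Z)-enal F6. The copper-catalysed vinylogous aldol–lactonisation with 15 (conditions of step 8, catalyst control) gives the (R)-6-[(Z)-alkenyl]pyranone F7. mCPBA/NaHCO3 (CH2Cl2, 0 °C) epoxidises the isolated cis-alkene; in the A(1,3)-locked conformer the peracid is expected to approach anti to the C6–O bond, so the erythro cis-epoxide should be the main product (minor isomer removed by chromatography). The route is rejoined at 17.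

**Further compounds**

F1 | step 9 | (S)-3-oxo-5-[(2S,3S)-3-[(2R,6S)-6-methoxy-3,6-dihydro-2H-pyran-2-yl]oxiran-2-yl]pentan-2-yl (E)-3-[4-(tert-butyldimethylsilyloxy)phenyl]prop-2-enoate | C[C@H](OC(=O)/C=C/c1ccc(O[Si](C)(C)C(C)(C)C)cc1)C(=O)CC[C@@H]1O[C@@H]1[C@H]1CC=C[C@@H](OC)O1
F2 | step 9 | (S)-1-[(1S,2S)-2-[(S)-hydroxy[(2R,6S)-6-methoxy-3,6-dihydro-2H-pyran-2-yl]methyl]cyclopropyl]-1-oxopropan-2-yl (E)-3-[4-(tert-butyldimethylsilyloxy)phenyl]prop-2-enoate | C[C@H](OC(=O)/C=C/c1ccc(O[Si](C)(C)C(C)(C)C)cc1)C(=O)[C@H]1C[C@@H]1[C@H](O)[C@H]1CC=C[C@@H](OC)O1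
F3 | step 9 | (S)-1-[(1S,2S)-2-[(S)-hydroxy[(2R)-6-hydroxy-3,6-dihydro-2H-pyran-2-yl]methyl]cyclopropyl]-1-oxopropan-2-yl (E)-3-[4-(tert-butyldimethylsilyloxy)phenyl]prop-2-enoate (lactol, anomeric mixture) | C[C@H](OC(=O)/C=C/c1ccc(O[Si](C)(C)C(C)(C)C)cc1)C(=O)[C@H]1C[C@@H]1[C@H](O)[C@H]1CC=CC(O)O1
F4 | step 8 | (S)-5-[(2S,3R)-3-[(R)-1-hydroxybut-3-en-1-yl]oxiran-2-yl]-3-oxopentan-2-yl (E)-3-[4-(tert-butyldimethylsilyloxy)phenyl]prop-2-enoate | C[C@H](OC(=O)/C=C/c1ccc(O[Si](C)(C)C(C)(C)C)cc1)C(=O)CC[C@@H]1O[C@@H]1[C@H](O)CC=C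
F5 | step 8 | (S)-5-[(2S,3S)-3-[(R)-1-(acryloyloxy)but-3-en-1-yl]oxiran-2-yl]-3-oxopentan-2-yl (E)-3-[4-(tert-butyldimethylsilyloxy)phenyl]prop-2-enoate | C[C@H](OC(=O)/C=C/c1ccc(O[Si](C)(C)C(C)(C)C)cc1)C(=O)CC[C@@H]1O[C@@H]1[C@H](OC(=O)C=C)CC=C
F6 | step 5 | (S,Z)-3,8-dioxooct-6-en-2-yl (E)-3-[4-(tert-butyldimethylsilyloxy)phenyl]prop-2-enoate | C[C@H](OC(=O)/C=C/c1ccc(O[Si](C)(C)C(C)(C)C)cc1)C(=O)CC/C=C\C=O
F7 | step 5 | (S,Z)-3-oxo-7-[(R)-6-oxo-3,6-dihydro-2H-pyran-2-yl]hept-6-en-2-yl (E)-3-[4-(tert-butyldimethylsilyloxy)phenyl]prop-2-enoate | C[C@H](OC(=O)/C=C/c1ccc(O[Si](C)(C)C(C)(C)C)cc1)C(=O)CC/C=C\[C@H]1CC=CC(=O)O1
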